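Start from the constants: the two reacting steps have 3.0 M⁻¹ h⁻¹ and 4.3 M⁻¹ h⁻¹, and the balance with the idle adduct has 240 M⁻¹.

    reagent + single product → double product + by-product (k1 = 3.0 M⁻¹ h⁻¹)
    substrate + reagent → single product + by-product (k2 = 4.3 M⁻¹ h⁻¹)
    reagent + by-product ⇌ idle adduct, settled at all times (K3 = 240 M⁻¹)

substrate 0.10 M; reagent 2.50 equiv; time 5.0 d

- part of the substrate that has reacted at 5.0 d
- share of the unused reagent that is free and not bound as idle adduct, at 5.0 d

- amounts and yields of by-product count idle adduct too
- run time (flask): 5.0 d

My reckoning counts everything in fractions of the substrate charge.

1. Let x be the by-product made, idle adduct counted. Each reagent used makes one by-product, so the unused reagent, idle adduct counted, is 2.50 minus x.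
2. Multiply the balance constant by the substrate charge: the binding number, 24.0, is the ratio of bound to free reagent when free by-product equals the substrate charge. With free by-product w, the free share is one over (one plus binding number times w).
3. The idle adduct takes one of each, so w minus free reagent is 2x minus 2.50. Past x of 1.25, by-product is in excess and the idle adduct becomes the reagent's resting state.
4. The substrate's half-life at the charge, 0.645 h, is short against 5.0 d, so I take the substrate as used up, with x between 1.50 and 2. Then w runs from 0.500 to 1.50. I commit to the middle, 1.00, which gives a free share of 4.00%.
5. At that point the substrate's half-life is 2.24 d. Even at that pace throughout, c reaches 78.7%, and I expect more.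

The forecast says 98% and 3.5%, resting on “the adduct balance with by-product in excess of the unused reagent”; its free share is lower than mine.

The flask gives 98.0% and 3.51%, so the forecast held. In the flask, the substrate's half-life grows from 0.051 d at 0.0360 d to 2.8 d at 5.00 d, while free by-product reaches 1.15 of the charge, which with the binding number gives a free share of 3.51%. In the neighbour flask with 1.50 equiv, by-product and idle adduct together make x 1.31, so w is about 1.12 and the free share 3.60%; that flask stands at 3.58%.

The numbers of this flask were chosen freely; the result is computed.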